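**Plan**

1. Retrosynthetic cuts: first the aryl–O–CH2 ether bond (umbelliferone). Then, in the cyclohexanone, the bond between the CMe2 carbon and the ring CH that carries the side chain is re-drawn from that CH to the carbonyl carbon, which turns the ketone into a 1-(prop-1-en-2-yl)cyclopentan-1-ol. Last, the bond from that ring CH to the first side-chain CH2.
2. Enabling feature: in the six-membered ring the carbonyl carbon, the quaternary CMe2 carbon and the side-chain-bearing CH are contiguous (C(=O)–CMe2–CH), which is the retron of a semipinacol 1,2-shift. Taking CMe2 out of the ring leaves a cyclopentane (carbinol C, CH2, CH2, C(Me)O, CH) whose CH lies between two oxygenated carbons. That CH can be made by opening an epoxy alcohol with a carbon nucleophile, which the neopentyl CH of the cyclohexane would not allow.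
3. Forward order: (R)-linalool to the side-chain iodide (steps 1–4); 3-methylcyclopent-2-enone to the cis-epoxy alcohol (steps 5–6); copper-catalysed epoxide opening joins them (step 7); oxidation, silylation and isopropenyl addition (steps 8–10); ring enlargement of the cyclopentane to the cyclohexanone (step 11); deprotection and Mitsunobu etherification (steps 12–13).
4. Stereochemistry: the side-chain carbinol is the untouched carbinol carbon of (R)-linalool. In the ring, a CBS reduction sets a temporary carbinol centre (later the ketone carbon), the directed epoxidation relays it to both epoxide carbons, anti opening places the side chain trans to the tertiary OH, and the migrating CH keeps its configuration.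

Key step: step 11

Remark: (R)-(−)-linalool is taken as the enantiomerically enriched commercial material; its carbinol carbon is never touched and its geometry maps directly onto the (R)-configured side-chain carbinol of the target.

**Step 1**
Reactants: 1 (R)-(−)-linalool, (3R)-3,7-dimethylocta-1,6-dien-3-ol
Product: 3 (3R)-3,7-dimethyloct-6-ene-1,3-diol, via alkylborane 2 (not isolated)
Conditions: 9-BBN, THF, 0 °C to rt; then NaOH (aq.), H2O2, 0 °C to rt
Reagents that add atoms: hydrogen peroxide, OO
Why: Chemoselective anti-Markovnikov hydroboration–oxidation, in which 9-BBN should add to the monosubstituted vinyl group much faster than to the trisubstituted alkene, leaving the carbinol stereocentre untouched.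

**Step 2**
Reactants: 3 (3R)-3,7-dimethyloct-6-ene-1,3-diol
Product: 4 (4R)-2,2,4-trimethyl-4-(4-methylpent-3-en-1-yl)-1,3-dioxane
Conditions: 2,2-dimethoxypropane, PPTS (cat.), CH2Cl2, rt
Reagents that add atoms: 2,2-dimethoxypropane, COC(C)(C)OC
Why: Acetal exchange (acetonide formation) should mask the primary and the tertiary hydroxyl of the 1,3-diol as one base-stable 1,3-dioxane without touching the stereocentre.

**Step 3**
Reactants: 4 (4R)-2,2,4-trimethyl-4-(4-methylpent-3-en-1-yl)-1,3-dioxane
Product: 6 3-[(4R)-2,2,4-trimethyl-1,3-dioxan-4-yl]propanoic acid, via aldehyde 5 (not isolated)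
Conditions: RuCl3 hydrate (cat.), NaIO4, NaHCO3, MeCN/EtOAc/H2O, 0 °C to rt
Reagents that add atoms: sodium periodate, [Na+].[O-]I(=O)(=O)=O; water, O
Why: Ruthenium tetroxide-catalysed oxidative cleavage of the trisubstituted alkene should give the acid with loss of acetone, the bicarbonate buffer protecting the acetonide.

**Step 4**
Reactants: 6 3-[(4R)-2,2,4-trimethyl-1,3-dioxan-4-yl]propanoic acid
Product: 8 (4S)-4-(2-iodoethyl)-2,2,4-trimethyl-1,3-dioxane, via acyl hypoiodite 7 (not isolated)
Conditions: PhI(OAc)2, I2, cyclohexane, hν (tungsten lamp), 60 °C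
Reagents that add atoms: iodine, II
Why: Hunsdiecker-type radical iododecarboxylation, in which the acyl hypoiodite should homolyse, lose CO2 and transfer iodine to the primary radical, removing the one surplus carbon while the remote quaternary stereocentre stays untouched (the descriptor changes only because iodine changes the priorities).

**Step 5**
Reactants: 9 3-methylcyclopent-2-en-1-one
Product: 10 (1R)-3-methylcyclopent-2-en-1-ol
Conditions: (S)-2-methyl-CBS-oxazaborolidine (cat.), BH3·SMe2, THF, −20 °C; MeOH
Reagents that add atoms: none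
Why: Corey–Bakshi–Shibata reduction, in which the (S)-oxazaborolidine should treat the alkenyl flank of the carbonyl as the large group and deliver hydride to the face that gives the (R)-allylic alcohol.

**Step 6**
Reactants: 10 (1R)-3-methylcyclopent-2-en-1-ol
Product: 11 (1R,2R,5S)-5-methyl-6-oxabicyclo[3.1.0]hexan-2-ol (epoxide cis to the hydroxyl)
Conditions: VO(acac)2 (cat.), t-BuOOH, CH2Cl2, 0 °C to rt
Reagents that add atoms: tert-butyl hydroperoxide, CC(C)(C)OO
Why: Hydroxyl-directed vanadium-catalysed epoxidation should deliver oxygen to the alkene face syn to the OH, so the carbinol centre of step 5 sets both epoxide stereocentres.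

**Step 7**
Reactants: 8 (4S)-4-(2-iodoethyl)-2,2,4-trimethyl-1,3-dioxane; 11 (1R,2R,5S)-5-methyl-6-oxabicyclo[3.1.0]hexan-2-ol
Product: 14 (1S,2S,3R)-1-methyl-2-{2-[(4R)-2,2,4-trimethyl-1,3-dioxan-4-yl]ethyl}cyclopentane-1,3-diol, via magnesium alkoxide 12 (not isolated), via Grignard reagent 13 (not isolated)
Conditions: 11, i-PrMgCl (1 equiv), THF, −30 °C; in a separate flask 8, Mg, THF, rt; combine, CuI (cat.), −30 °C to 0 °C; NH4Cl (aq.)
Reagents that add atoms: none
Why: Copper-catalysed Grignard opening of the epoxide (SN2, anti) should occur at the secondary epoxide carbon and not at the methyl-bearing tertiary one, with inversion, so that the side chain ends up trans to the tertiary hydroxyl, whose C–O bond and configuration are kept; the pre-formed cis alkoxide saves Grignard reagent and cannot undergo a Payne shift.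

**Step 8**
Reactants: 14 (1S,2S,3R)-1-methyl-2-{2-[(4R)-2,2,4-trimethyl-1,3-dioxan-4-yl]ethyl}cyclopentane-1,3-diol
Product: 15 (2R,3S)-3-hydroxy-3-methyl-2-{2-[(4R)-2,2,4-trimethyl-1,3-dioxan-4-yl]ethyl}cyclopentan-1-one
Conditions: Dess–Martin periodinane, NaHCO3, CH2Cl2, 0 °C to rt
Reagents that add atoms: none
Why: Dess–Martin oxidation can only oxidise the secondary alcohol, and the buffered non-basic medium should spare the β-hydroxy ketone from dehydration and the α-stereocentre from epimerisation; the temporary carbinol centre is removed here.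

**Step 9**
Reactants: 15 (2R,3S)-3-hydroxy-3-methyl-2-{2-[(4R)-2,2,4-trimethyl-1,3-dioxan-4-yl]ethyl}cyclopentan-1-one
Product: 16 (2R,3S)-3-methyl-3-[(triethylsilyl)oxy]-2-{2-[(4R)-2,2,4-trimethyl-1,3-dioxan-4-yl]ethyl}cyclopentan-1-one
Conditions: Et3SiOTf, 2,6-lutidine, CH2Cl2, −78 °C
Reagents that add atoms: triethylsilyl trifluoromethanesulfonate, CC[Si](CC)(CC)OS(=O)(=O)C(F)(F)F
Why: Silylation of the tertiary alcohol with the silyl triflate at low temperature should cap the oxygen so that it neither triggers retro-aldol cleavage in step 10 nor traps the cationic centre in step 11.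

**Step 10**
Reactants: 16 (2R,3S)-3-methyl-3-[(triethylsilyl)oxy]-2-{2-[(4R)-2,2,4-trimethyl-1,3-dioxan-4-yl]ethyl}cyclopentan-1-one
Product: 17 (1S,2S,3S)-3-methyl-1-(prop-1-en-2-yl)-3-[(triethylsilyl)oxy]-2-{2-[(4R)-2,2,4-trimethyl-1,3-dioxan-4-yl]ethyl}cyclopentan-1-ol
Conditions: CeCl3 (anhydrous), isopropenylmagnesium bromide, THF, −78 °C; NH4Cl (aq.)
Reagents that add atoms: isopropenylmagnesium bromide, CC(=C)[Mg]Br
Why: Organocerium 1,2-addition, whose low basicity should avoid enolisation and β-elimination of the silyloxy group; attack is expected anti to the α side chain, but the new carbinol centre is destroyed in step 11, so either epimer serves.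

**Step 11**
Reactants: 17 (1S,2S,3S)-3-methyl-1-(prop-1-en-2-yl)-3-[(triethylsilyl)oxy]-2-{2-[(4R)-2,2,4-trimethyl-1,3-dioxan-4-yl]ethyl}cyclopentan-1-ol
Product: 18 (3S,4S)-2,2,4-trimethyl-4-[(triethylsilyl)oxy]-3-{2-[(4R)-2,2,4-trimethyl-1,3-dioxan-4-yl]ethyl}cyclohexan-1-one
Conditions: [N,N'-bis(3,5-di-tert-butylsalicylidene)-1,2-cyclohexanediaminato]cobalt (C36H52CoN2O2, divalent cobalt, cat.), N-fluoro-2,4,6-trimethylpyridinium tetrafluoroborate, PhSiH3, acetone, 0 °C to rt
Reagents that add atoms: none
Why: A cobalt hydride, formed from the cobalt salen complex, the N-fluoropyridinium oxidant and PhSiH3, should transfer a hydrogen atom to the terminal CH2 of the isopropenyl group (Markovnikov), and the tertiary radical is then captured and oxidised at cobalt to a tertiary cation equivalent on the CMe2 carbon next to the carbinol carbon. The ring CH bearing the side chain then shifts from the carbinol carbon to this carbon while O–H becomes C=O; this is a hydrogen-atom-transfer-initiated radical–polar crossover semipinacol rearrangement, the closest known type being the catalytic semipinacol ring enlargement of 1-(prop-1-en-2-yl)cycloalkanols. No ring is closed by cyclisation: the cyclohexanone arises from the cyclopentane by this 1,2-shift, which inserts the new quaternary CMe2 carbon between the carbonyl carbon and the ring CH. No new stereocentre is formed; the migrating CH moves with retention, the silyloxy-bearing carbon is not involved, and the carbinol centre of step 10 disappears, so both epimers of 17 converge on 18. The step needs migration of the ring CH and not of the ring CH2, and a 1,2-shift and not oxirane or ether closure: the CH is the more substituted and better migrating carbon, relief of cyclopentane strain on going to the six-membered ketone favours the shift over oxirane formation, and the triethylsilyl cap keeps the tertiary oxygen from trapping the cation.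

**Step 12**
Reactants: 18 (3S,4S)-2,2,4-trimethyl-4-[(triethylsilyl)oxy]-3-{2-[(4R)-2,2,4-trimethyl-1,3-dioxan-4-yl]ethyl}cyclohexan-1-one
Product: 19 (3S,4S)-3-[(3R)-3,5-dihydroxy-3-methylpentyl]-4-hydroxy-2,2,4-trimethylcyclohexan-1-one
Conditions: HCl (0.5 M aq.), THF, rt
Reagents that add atoms: none
Why: Mild acid hydrolysis should cleave the acetonide and the tertiary silyl ether in one operation; no stereocentre is α to the ketone and no β-hydroxy ketone is present, so neither epimerisation nor retro-aldol cleavage is expected.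

**Step 13**
Reactants: 19 (3S,4S)-3-[(3R)-3,5-dihydroxy-3-methylpentyl]-4-hydroxy-2,2,4-trimethylcyclohexan-1-one; 20 umbelliferone (7-hydroxy-2H-chromen-2-one)
Product: 21 (3S,4S)-4-hydroxy-3-{(3R)-3-hydroxy-3-methyl-5-[(2-oxo-2H-chromen-7-yl)oxy]pentyl}-2,2,4-trimethylcyclohexan-1-one (target)
Conditions: PPh3, DIAD, THF, 0 °C to rt
Reagents that add atoms: none
Why: Mitsunobu etherification, in which only the primary alcohol should be activated in the presence of the two tertiary alcohols and the acidic phenol displaces the oxyphosphonium group at CH2, so no stereocentre is involved.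

**Compound list**

1 | (R)-(−)-linalool, (3R)-3,7-dimethylocta-1,6-dien-3-ol | C=C[C@](C)(O)CCC=C(C)C | starting material
2 | 9-[(3S)-3-hydroxy-3,7-dimethyloct-6-en-1-yl]-9-borabicyclo[3.3.1]nonane (same geometry as 1; boron on the former terminal vinyl carbon) | B1(CC[C@](C)(O)CCC=C(C)C)C2CCCC1CCC2 | intermediate
3 | (3R)-3,7-dimethyloct-6-ene-1,3-diol | OCC[C@](C)(O)CCC=C(C)C | intermediate
4 | (4R)-2,2,4-trimethyl-4-(4-methylpent-3-en-1-yl)-1,3-dioxane | CC(C)=CCC[C@]1(C)CCOC(C)(C)O1 | intermediate
5 | 3-[(4R)-2,2,4-trimethyl-1,3-dioxan-4-yl]propanal | O=CCC[C@]1(C)CCOC(C)(C)O1 | intermediate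
6 | 3-[(4R)-2,2,4-trimethyl-1,3-dioxan-4-yl]propanoic acid | OC(=O)CC[C@]1(C)CCOC(C)(C)O1 | intermediate
7 | 3-[(4R)-2,2,4-trimethyl-1,3-dioxan-4-yl]propanoyl hypoiodite | IOC(=O)CC[C@]1(C)CCOC(C)(C)O1 | intermediate
8 | (4S)-4-(2-iodoethyl)-2,2,4-trimethyl-1,3-dioxane | ICC[C@]1(C)CCOC(C)(C)O1 | intermediate
9 | 3-methylcyclopent-2-en-1-one | O=C1CCC(C)=C1 | starting material
10 | (1R)-3-methylcyclopent-2-en-1-ol | O[C@@H]1CCC(C)=C1 | intermediate
11 | (1R,2R,5S)-5-methyl-6-oxabicyclo[3.1.0]hexan-2-ol (epoxide cis to OH) | O[C@@H]1CC[C@]2(C)O[C@H]12 | intermediate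
12 | chloromagnesium (1R,2R,5S)-5-methyl-6-oxabicyclo[3.1.0]hexan-2-olate | Cl[Mg]O[C@@H]1CC[C@]2(C)O[C@H]12 | intermediate
13 | {2-[(4S)-2,2,4-trimethyl-1,3-dioxan-4-yl]ethyl}magnesium iodide | I[Mg]CC[C@]1(C)CCOC(C)(C)O1 | intermediate
14 | (1S,2S,3R)-1-methyl-2-{2-[(4R)-2,2,4-trimethyl-1,3-dioxan-4-yl]ethyl}cyclopentane-1,3-diol (side chain trans to both hydroxyls) | O[C@@H]1CC[C@](C)(O)[C@H]1CC[C@]2(C)CCOC(C)(C)O2 | intermediate
15 | (2R,3S)-3-hydroxy-3-methyl-2-{2-[(4R)-2,2,4-trimethyl-1,3-dioxan-4-yl]ethyl}cyclopentan-1-one | O=C1CC[C@](C)(O)[C@H]1CC[C@]2(C)CCOC(C)(C)O2 | intermediate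
16 | (2R,3S)-3-methyl-3-[(triethylsilyl)oxy]-2-{2-[(4R)-2,2,4-trimethyl-1,3-dioxan-4-yl]ethyl}cyclopentan-1-one | O=C1CC[C@](C)(O[Si](CC)(CC)CC)[C@H]1CC[C@]2(C)CCOC(C)(C)O2 | intermediate
17 | (1S,2S,3S)-3-methyl-1-(prop-1-en-2-yl)-3-[(triethylsilyl)oxy]-2-{2-[(4R)-2,2,4-trimethyl-1,3-dioxan-4-yl]ethyl}cyclopentan-1-ol (isopropenyl trans to the side chain) | CC(=C)[C@]1(O)CC[C@](C)(O[Si](CC)(CC)CC)[C@H]1CC[C@]2(C)CCOC(C)(C)O2 | intermediate
18 | (3S,4S)-2,2,4-trimethyl-4-[(triethylsilyl)oxy]-3-{2-[(4R)-2,2,4-trimethyl-1,3-dioxan-4-yl]ethyl}cyclohexan-1-one | CC1(C)C(=O)CC[C@](C)(O[Si](CC)(CC)CC)[C@H]1CC[C@]2(C)CCOC(C)(C)O2 | intermediate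
19 | (3S,4S)-3-[(3R)-3,5-dihydroxy-3-methylpentyl]-4-hydroxy-2,2,4-trimethylcyclohexan-1-one | CC1(C)C(=O)CC[C@](C)(O)[C@H]1CC[C@@](C)(O)CCO | intermediate
20 | umbelliferone, 7-hydroxy-2H-chromen-2-one | Oc1ccc2ccc(=O)oc2c1 | starting material
21 | (3S,4S)-4-hydroxy-3-{(3R)-3-hydroxy-3-methyl-5-[(2-oxo-2H-chromen-7-yl)oxy]pentyl}-2,2,4-trimethylcyclohexan-1-one | CC1(C)C(=O)CC[C@](C)(O)[C@H]1CC[C@@](C)(O)CCOc1ccc2ccc(=O)oc2c1 | target

**Step count and risks**

Total steps: 13. Longest linear sequence: 11 steps (steps 1–4 and 7–13, from linalool).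

Most likely to fail, step 11: the cationic organocobalt intermediate may collapse by attack of the carbinol oxygen (oxirane formation), the tertiary radical may simply be reduced, or the ring CH2 may migrate in competition with the ring CH. The fallback sets out from ketone 16 and returns at ketone 18. Addition of 2-lithio-2-(methylselanyl)propane (from 2,2-bis(methylselanyl)propane and n-BuLi, THF, −78 °C) to 16 should give the β-hydroxyalkyl selenide (1S,2S,3S)-3-methyl-1-[2-(methylselanyl)propan-2-yl]-3-[(triethylsilyl)oxy]-2-{2-[(4R)-2,2,4-trimethyl-1,3-dioxan-4-yl]ethyl}cyclopentan-1-ol F1. Activation of selenium with AgBF4 on neutral Al2O3 in CH2Cl2 turns the methylselanyl group into a leaving group on the CMe2 carbon, and the 1,2-shift of the more substituted ring carbon should then give 18 by a two-electron path with no alkene, no radical and no cobalt-bound cation. It does not remove the risk of CH2 migration, which is intrinsic to the precursor.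

Second, step 7: the Grignard reagent may act as a base and isomerise the epoxide to an allylic alcohol, iodide from the magnesium salts may open the epoxide, or substitution next to the alkoxide may be too slow. The fallback sets out from iodide 8 and alkoxide 12 and returns at diol 14. Displacement of iodide in 8 with PhSO2Na (DMF, rt) should give (4S)-2,2,4-trimethyl-4-[2-(phenylsulfonyl)ethyl]-1,3-dioxane F2. Deprotonation with n-BuLi (THF, −78 °C) gives the α-lithio sulfone F3, a stabilised and less basic carbanion, which in THF/DMPU should open the epoxide of 12 at the same secondary carbon with inversion. This gives the hydroxy sulfone F4 (diol 14 carrying a phenylsulfonyl group on the side-chain carbon attached to the ring, as a mixture of epimers at that carbon). Reductive desulfonylation (Mg, MeOH) should then give 14.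

Third, step 5: the two flanks of the carbonyl (CH2 and CH=) differ little, so facial discrimination in the reduction may be insufficient and would lower the enantiomeric purity of the ring and give diastereomers after step 7. The fallback sets out from enone 9 and returns at alcohol 10. Luche reduction (NaBH4, CeCl3·7H2O, MeOH, 0 °C) should give racemic 3-methylcyclopent-2-en-1-ol F5. Lipase-catalysed kinetic resolution (Candida antarctica lipase B, vinyl acetate, MTBE, rt) is expected to acylate the (R)-enantiomer to (1R)-3-methylcyclopent-2-en-1-yl acetate F6, which is separated from the unreacted enantiomer. Methanolysis (K2CO3, MeOH) should give 10.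

**Further compounds**

F1 | step 11 | (1S,2S,3S)-3-methyl-1-[2-(methylselanyl)propan-2-yl]-3-[(triethylsilyl)oxy]-2-{2-[(4R)-2,2,4-trimethyl-1,3-dioxan-4-yl]ethyl}cyclopentan-1-ol | C[Se]C(C)(C)[C@]1(O)CC[C@](C)(O[Si](CC)(CC)CC)[C@H]1CC[C@]2(C)CCOC(C)(C)O2
F2 | step 7 | (4S)-2,2,4-trimethyl-4-[2-(phenylsulfonyl)ethyl]-1,3-dioxane | O=S(=O)(CC[C@]1(C)CCOC(C)(C)O1)c1ccccc1
F3 | step 7 | α-lithio derivative of sulfone F2 (lithium on the carbon next to sulfur) | [Li]C(C[C@]1(C)CCOC(C)(C)O1)S(=O)(=O)c1ccccc1
F4 | step 7 | hydroxy sulfone: diol 14 with a phenylsulfonyl group on the side-chain carbon attached to the ring (epimers at that carbon) | O[C@@H]1CC[C@](C)(O)[C@H]1C(C[C@]2(C)CCOC(C)(C)O2)S(=O)(=O)c1ccccc1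
F5 | step 5 | racemic 3-methylcyclopent-2-en-1-ol | OC1CCC(C)=C1
F6 | step 5 | (1R)-3-methylcyclopent-2-en-1-yl acetate | CC(=O)O[C@@H]1CCC(C)=C1
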